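The route rests on disconnecting the fully substituted carbinol carbon C-2 of the but-3-en-2-ol linker from the neighbouring alkene carbon C-3. The key step exploits that C-2 (bearing OH, CH3 and C-1 of ring B) is a methyl ketone in disguise and that the E-CH=CH unit leading to ring A is a terminal alkyne in disguise. Hydrozirconation of the ring A alkyne, transfer to zinc and ligand-controlled, titanium-catalysed addition to the ring B methyl ketone unite a C11 and a C9 fragment, fix the E geometry and set the C-2 configuration in one operation. Ring B (syn-bromohydrin) derives from (S)-limonene, ring A (bromo-exo-methylene) from geranyl acetate.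

Key step: step 11

Remark: ring A is the 3-bromo-2,2-dimethyl-6-methylidenecyclohexyl ring, ring B the 3-bromo-4-hydroxy-4-methylcyclohexyl ring; the linker is numbered as but-3-en-2-ol.

Assumption: the ligand in step 11 is the bis(sulfonamide) diol made from (1S,2S)-cyclohexane-1,2-diamine and (1R)-(−)-camphor-10-sulfonyl chloride, then NaBH4 (exo,exo-diol). Its sense of induction on ketone 7 is taken from aryl methyl ketones, with the cyclohexyl group in the place of aryl; if the sense proves opposite, the mirror-image ligand is used.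

Step 1
Reactants: 1 (S)-(−)-limonene
Product: 3 (1R,2R,4S)-1-methyl-4-(prop-1-en-2-yl)cyclohexane-1,2-diol, via limonene 1,2-oxide 2 (not isolated)
Conditions: mCPBA (1.0 equiv), CH2Cl2, 0 °C; then 1% aq. H2SO4, THF, 0 °C to rt
Reagents that add atoms: mCPBA O=C(OO)c1cccc(Cl)c1; water O
Why: Prilezhaev epoxidation picks the more electron-rich trisubstituted ring alkene, and acid-catalysed trans-diaxial (Fürst–Plattner) hydrolysis makes both epoxide diastereomers converge on the same trans-diol, which fixes C-1 and C-2 relative to the C-4 centre of limonene.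

Step 2
Reactants: 3 (1R,2R,4S)-1-methyl-4-(prop-1-en-2-yl)cyclohexane-1,2-diol
Product: 6 {[(1R,2S,4S)-2-bromo-1-methyl-4-(prop-1-en-2-yl)cyclohexyl]oxy}(trimethyl)silane, via hydroxy triflate 4 (not isolated), via silyloxy triflate 5 (not isolated)
Conditions: Tf2O, 2,6-lutidine, CH2Cl2, −78 °C; TMSOTf, −78 °C; Bu4NBr, −78 °C to rt
Reagents that add atoms: trimethylsilyl trifluoromethanesulfonate C[Si](C)(C)OS(=O)(=O)C(F)(F)F; tetrabutylammonium bromide CCCC[N+](CCCC)(CCCC)CCCC.[Br-]
Why: Chemoselective triflation of the secondary hydroxyl, silylation of the tertiary hydroxyl (which blocks its closure to the epoxide) and SN2 displacement of the axial triflate by bromide from the equatorial side invert C-2 and place bromine cis to the silyloxy group, the β-oxygen disfavouring ionisation.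

Step 3
Reactants: 6 {[(1R,2S,4S)-2-bromo-1-methyl-4-(prop-1-en-2-yl)cyclohexyl]oxy}(trimethyl)silane
Product: 7 1-[(1S,3S,4R)-3-bromo-4-methyl-4-(trimethylsilyloxy)cyclohexyl]ethan-1-one
Conditions: O3, CH2Cl2, −78 °C; then PPh3
Reagents that add atoms: ozone [O-][O+]=O
Why: Ozonolysis with reductive work-up cleaves the only alkene to the methyl ketone under neutral conditions that leave the bromide, the silyl ether and all stereocentres untouched.

Step 4
Reactants: 8 geranyl acetate
Product: 9 (2E)-5-[(2S)-3,3-dimethyloxiran-2-yl]-3-methylpent-2-en-1-yl acetate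
Conditions: L-fructose-derived Shi ketone (30 mol %), Oxone (2KHSO5·KHSO4·K2SO4), K2CO3, Bu4NHSO4, MeCN/dimethoxymethane/aq. Na2B4O7 buffer, 0 °C
Reagents that add atoms: potassium peroxymonosulfate [K+].[O-]S(=O)(=O)OO
Why: Shi asymmetric epoxidation: the chiral dioxirane attacks the terminal trisubstituted alkene (the 2,3-alkene is deactivated by the allylic acetate) through a spiro transition state, and the L-fructose-derived ketone should give the (S)-epoxide.

Step 5
Reactants: 9 (2E)-5-[(2S)-3,3-dimethyloxiran-2-yl]-3-methylpent-2-en-1-yl acetate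
Product: 10 [(1R,3S)-3-hydroxy-2,2-dimethyl-6-methylidenecyclohexyl]methyl acetate
Conditions: Cp2TiCl2 (2.2 equiv), Mn dust, THF, rt; aq. NaH2PO4 work-up
Reagents that add atoms: none
Why: Titanocene-mediated radical epoxypolyene cyclisation: Cp2TiCl (trivalent titanium) opens the epoxide to the tertiary radical, 6-endo addition through a chair transition state with the titanoxy and acetoxymethyl groups equatorial sets C-1 cis to the hydroxyl from the epoxide centre, and trapping of the new tertiary radical by a second Cp2TiCl with loss of Cp2Ti(H)Cl should give the exocyclic alkene (any trans isomer is removed by chromatography).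

Step 6
Reactants: 10 [(1R,3S)-3-hydroxy-2,2-dimethyl-6-methylidenecyclohexyl]methyl acetate
Product: 11 [(1R)-2,2-dimethyl-6-methylidene-3-oxocyclohexyl]methyl acetate
Conditions: Dess–Martin periodinane, CH2Cl2, rt
Reagents that add atoms: none
Why: Dess–Martin oxidation of the secondary alcohol under neutral conditions; the C-1 centre cannot be enolised through this ketone because the quaternary C-2 lies between them.

Step 7
Reactants: 11 [(1R)-2,2-dimethyl-6-methylidene-3-oxocyclohexyl]methyl acetate
Product: 13 (1R,3R)-3-(hydroxymethyl)-2,2-dimethyl-4-methylidenecyclohexan-1-ol, via axial hydroxy acetate 12 (not isolated)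
Conditions: LiBH(s-Bu)3 (1.2 equiv), THF, −78 °C; then MeOH, K2CO3 (cat.), rt
Reagents that add atoms: none
Why: The bulky hydride attacks the ketone from the equatorial side and should give the axial alcohol trans to the side chain (reagent-size-controlled ketone reduction), and base-catalysed methanolysis then removes the acetate in the same flask.

Step 8
Reactants: 13 (1R,3R)-3-(hydroxymethyl)-2,2-dimethyl-4-methylidenecyclohexan-1-ol
Product: 14 (1R,3R)-3-hydroxy-2,2-dimethyl-6-methylidenecyclohexane-1-carbaldehyde
Conditions: TEMPO (10 mol %), PhI(OAc)2, CH2Cl2, rt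
Reagents that add atoms: none
Why: Oxoammonium oxidation is selective for the primary alcohol over the hindered axial secondary one and is non-basic, so the β,γ-unsaturated aldehyde should not isomerise.

Step 9
Reactants: 14 (1R,3R)-3-hydroxy-2,2-dimethyl-6-methylidenecyclohexane-1-carbaldehyde
Product: 15 (1R,3S)-3-ethynyl-2,2-dimethyl-4-methylidenecyclohexan-1-ol
Conditions: TMSCHN2, n-BuLi, THF, −78 °C; then 14, −78 to 0 °C
Reagents that add atoms: trimethylsilyldiazomethane C[Si](C)(C)C=[N+]=[N-]
Why: Colvin homologation: the lithiated diazo reagent adds to the aldehyde at low temperature, Peterson elimination and loss of N2 give an alkylidene carbene whose 1,2-hydrogen shift gives the terminal alkyne without touching the stereocentres (a second equivalent covers the free hydroxyl).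

Step 10
Reactants: 15 (1R,3S)-3-ethynyl-2,2-dimethyl-4-methylidenecyclohexan-1-ol
Product: 16 (1S,3S)-1-bromo-3-ethynyl-2,2-dimethyl-4-methylidenecyclohexane
Conditions: CBr4, P(n-Oct)3, toluene, 70 °C
Reagents that add atoms: carbon tetrabromide BrC(Br)(Br)Br
Why: Appel reaction: the alkoxyphosphonium ion of the axial neopentyl-type alcohol is displaced by bromide from the equatorial side (SN2, inversion), which should give the equatorial bromide cis to the ethynyl group.

Step 11
Reactants: 16 (1S,3S)-1-bromo-3-ethynyl-2,2-dimethyl-4-methylidenecyclohexane; 7 1-[(1S,3S,4R)-3-bromo-4-methyl-4-(trimethylsilyloxy)cyclohexyl]ethan-1-one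
Product: 19 (2S,3E)-4-[(1R,3S)-3-bromo-2,2-dimethyl-6-methylidenecyclohexyl]-2-[(1S,3S,4R)-3-bromo-4-methyl-4-(trimethylsilyloxy)cyclohexyl]but-3-en-2-ol, via alkenylzirconocene chloride 17 (not isolated), via alkenyl(methyl)zinc 18 (not isolated)
Conditions: Cp2Zr(H)Cl (1.05 equiv), CH2Cl2, rt; then Me2Zn, toluene, −78 °C; then bis(sulfonamide) diol ligand (10 mol %), Ti(OiPr)4 (1.2 equiv), 7, toluene, rt
Reagents that add atoms: none
Why: Syn-hydrozirconation of the terminal alkyne of 16 places zirconium on the terminal carbon and fixes the E geometry, Zr-to-Zn exchange with Me2Zn gives 18, and its alkenyl group is transferred to the carbonyl carbon of 7 inside a chiral titanium bis(sulfonamide) diolate complex. The closest known reaction type is the catalytic asymmetric alkenylation of ketones with alkenylzinc reagents made by hydrozirconation and transmetalation. No ring is closed. The one new stereocentre, carbinol C-2, is set under catalyst control: the ligand should deliver the alkenyl group to the Re face of the ketone (O > ring B carbon > CH3), the large cyclohexyl and small methyl groups being told apart as aryl and methyl are in acetophenones, while the α-centre of 7 with its two near-identical ring branches exerts little bias of its own. The step needs chemoselectivity (alkyne over the exocyclic 1,1-disubstituted alkene in hydrozirconation, alkenyl over methyl transfer, addition over enolisation, both secondary bromides untouched), which the faster hydrozirconation of alkynes, the higher transfer aptitude of sp2 carbon from zinc and the low basicity of organozinc reagents should secure; the tertiary hydroxyl of ring B is masked as its trimethylsilyl ether so that it does not consume the reagent.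

Step 12
Reactants: 19 (2S,3E)-4-[(1R,3S)-3-bromo-2,2-dimethyl-6-methylidenecyclohexyl]-2-[(1S,3S,4R)-3-bromo-4-methyl-4-(trimethylsilyloxy)cyclohexyl]but-3-en-2-ol
Product: 20 (2S,3E)-4-[(1R,3S)-3-bromo-2,2-dimethyl-6-methylidenecyclohexyl]-2-[(1S,3S,4R)-3-bromo-4-hydroxy-4-methylcyclohexyl]but-3-en-2-ol
Conditions: Bu4NF, AcOH, THF, 0 °C
Reagents that add atoms: none
Why: Fluoride-mediated desilylation of the tertiary trimethylsilyl ether, buffered with acetic acid so that the tertiary allylic alcohol and the cis-bromohydrin see neither strong acid nor strong base.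

Compound list
1 | (S)-(−)-limonene, (4S)-1-methyl-4-(prop-1-en-2-yl)cyclohex-1-ene | C=C(C)[C@H]1CCC(C)=CC1 | starting material
2 | (4S)-limonene 1,2-oxide, both epoxide diastereomers | C=C(C)[C@H]1CCC2(C)OC2C1 | intermediate
3 | (1R,2R,4S)-1-methyl-4-(prop-1-en-2-yl)cyclohexane-1,2-diol | C=C(C)[C@H]1CC[C@@](C)(O)[C@H](O)C1 | intermediate
4 | (1R,2R,5S)-2-hydroxy-2-methyl-5-(prop-1-en-2-yl)cyclohexyl trifluoromethanesulfonate | C=C(C)[C@H]1CC[C@@](C)(O)[C@H](OS(=O)(=O)C(F)(F)F)C1 | intermediate
5 | (1R,2R,5S)-2-methyl-5-(prop-1-en-2-yl)-2-(trimethylsilyloxy)cyclohexyl trifluoromethanesulfonate | C=C(C)[C@H]1CC[C@@](C)(O[Si](C)(C)C)[C@H](OS(=O)(=O)C(F)(F)F)C1 | intermediate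
6 | {[(1R,2S,4S)-2-bromo-1-methyl-4-(prop-1-en-2-yl)cyclohexyl]oxy}(trimethyl)silane | C=C(C)[C@H]1CC[C@@](C)(O[Si](C)(C)C)[C@@H](Br)C1 | intermediate
7 | 1-[(1S,3S,4R)-3-bromo-4-methyl-4-(trimethylsilyloxy)cyclohexyl]ethan-1-one | CC(=O)[C@H]1CC[C@@](C)(O[Si](C)(C)C)[C@@H](Br)C1 | intermediate
8 | geranyl acetate, (2E)-3,7-dimethylocta-2,6-dien-1-yl acetate | CC(C)=CCC/C(C)=C/COC(C)=O | starting material
9 | (2E)-5-[(2S)-3,3-dimethyloxiran-2-yl]-3-methylpent-2-en-1-yl acetate | CC1(C)O[C@H]1CC/C(C)=C/COC(C)=O | intermediate
10 | [(1R,3S)-3-hydroxy-2,2-dimethyl-6-methylidenecyclohexyl]methyl acetate (hydroxyl and acetoxymethyl cis) | C=C1CC[C@H](O)C(C)(C)[C@@H]1COC(C)=O | intermediate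
11 | [(1R)-2,2-dimethyl-6-methylidene-3-oxocyclohexyl]methyl acetate | C=C1CCC(=O)C(C)(C)[C@@H]1COC(C)=O | intermediate
12 | [(1R,3R)-3-hydroxy-2,2-dimethyl-6-methylidenecyclohexyl]methyl acetate (axial hydroxyl, trans) | C=C1CC[C@@H](O)C(C)(C)[C@@H]1COC(C)=O | intermediate
13 | (1R,3R)-3-(hydroxymethyl)-2,2-dimethyl-4-methylidenecyclohexan-1-ol | C=C1CC[C@@H](O)C(C)(C)[C@@H]1CO | intermediate
14 | (1R,3R)-3-hydroxy-2,2-dimethyl-6-methylidenecyclohexane-1-carbaldehyde | C=C1CC[C@@H](O)C(C)(C)[C@@H]1C=O | intermediate
15 | (1R,3S)-3-ethynyl-2,2-dimethyl-4-methylidenecyclohexan-1-ol | C=C1CC[C@@H](O)C(C)(C)[C@@H]1C#C | intermediate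
16 | (1S,3S)-1-bromo-3-ethynyl-2,2-dimethyl-4-methylidenecyclohexane (bromine and ethynyl cis) | C=C1CC[C@H](Br)C(C)(C)[C@@H]1C#C | intermediate
17 | alkenylzirconocene chloride, (E)-RCH=CH–Zr(Cl)Cp2 with R = (1R,3S)-3-bromo-2,2-dimethyl-6-methylidenecyclohexyl | C=C1CC[C@H](Br)C(C)(C)[C@@H]1/C=C/[Zr](Cl)(C1C=CC=C1)C1C=CC=C1 | intermediate
18 | alkenyl(methyl)zinc, (E)-RCH=CH–ZnCH3 with the same R | C=C1CC[C@H](Br)C(C)(C)[C@@H]1/C=C/[Zn]C | intermediate
19 | (2S,3E)-4-[(1R,3S)-3-bromo-2,2-dimethyl-6-methylidenecyclohexyl]-2-[(1S,3S,4R)-3-bromo-4-methyl-4-(trimethylsilyloxy)cyclohexyl]but-3-en-2-ol | C=C1CC[C@H](Br)C(C)(C)[C@@H]1/C=C/[C@@](C)(O)[C@H]1CC[C@@](C)(O[Si](C)(C)C)[C@@H](Br)C1 | intermediate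
20 | (2S,3E)-4-[(1R,3S)-3-bromo-2,2-dimethyl-6-methylidenecyclohexyl]-2-[(1S,3S,4R)-3-bromo-4-hydroxy-4-methylcyclohexyl]but-3-en-2-ol | C=C1CC[C@H](Br)C(C)(C)[C@@H]1/C=C/[C@@](C)(O)[C@H]1CC[C@@](C)(O)[C@@H](Br)C1 | target

Total step count: 12. Longest linear sequence: 9 steps (steps 4 to 12, from geranyl acetate); the ring B branch is 3 steps long before the union.

Steps most likely to fail

1. Step 11. Alkenyl transfer to the hindered, enolisable dialkyl ketone may be slow, so that methyl transfer and enolisation compete, and the catalyst may tell the two sp3 flanks of the ketone apart poorly (low facial selectivity). The fallback sets out from 16 and 7 and comes back to the route at 20; it separates bond formation from the setting of the alkene geometry. Alkyne 16 is deprotonated (LiN(SiMe3)2, THF, −78 °C), transferred to CeCl3 and added to 7; this non-basic alkynylcerium addition forms the same carbon–carbon bond and should give the propargylic tertiary alcohol F1, whose C-2 epimer, if formed, is removed by chromatography at this stage. Ruthenium-catalysed trans-hydrosilylation ([Cp*Ru(MeCN)3]PF6, BnMe2SiH, CH2Cl2) should give the (Z)-vinylsilane F2. Bu4NF with CuI in THF then removes the carbon-bound silyl group with retention of geometry and the trimethylsilyl ether at once, giving 20.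

2. Step 2. The hydroxy triflate 4 may close to the epoxide through the anti-periplanar tertiary hydroxyl before it is silylated, and in the displacement E2 elimination towards C-3 may compete with substitution next to the fully substituted carbon. The fallback sets out from 3 and comes back at 6; it differentiates the hydroxyls before any leaving group exists and runs the substitution through an alkoxyphosphonium ion. Selective acetylation of the secondary hydroxyl (Ac2O, pyridine) gives the monoacetate F3, and silylation of the tertiary hydroxyl (TMSOTf, 2,6-lutidine) gives the silyl ether acetate F4. Reductive removal of the acetate (i-Bu2AlH, CH2Cl2, −78 °C) gives the mono-protected alcohol F5, and Appel bromination (CBr4, P(n-Oct)3, toluene, 60 °C) with inversion gives 6.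

3. Step 9. The lithiated diazo reagent may deprotonate the hindered β,γ-unsaturated aldehyde instead of adding to it, which moves the exocyclic alkene into conjugation. The fallback sets out from 14 and comes back at 18 inside step 11; it bypasses the alkyne and makes the alkenyl metal from an alkenyl iodide. Takai iodo-olefination of 14 (CrCl2, CHI3, THF, 0 °C, non-basic) should give the (E)-iodoalkene alcohol F6, and Appel bromination as in step 10 gives the bromo (E)-iodoalkene F7. Iodine–lithium exchange (t-BuLi, 2 equiv, Et2O, −100 °C) followed by MeZnCl gives the alkenyl(methyl)zinc 18, which is used in step 11 from the transmetalated stage on.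

Further compounds
F1 | step 11 | (2S)-4-[(1S,3S)-3-bromo-2,2-dimethyl-6-methylidenecyclohexyl]-2-[(1S,3S,4R)-3-bromo-4-methyl-4-(trimethylsilyloxy)cyclohexyl]but-3-yn-2-ol | C=C1CC[C@H](Br)C(C)(C)[C@@H]1C#C[C@@](C)(O)[C@H]1CC[C@@](C)(O[Si](C)(C)C)[C@@H](Br)C1
F2 | step 11 | (2S,3Z)-4-[benzyl(dimethyl)silyl]-4-[(1R,3S)-3-bromo-2,2-dimethyl-6-methylidenecyclohexyl]-2-[(1S,3S,4R)-3-bromo-4-methyl-4-(trimethylsilyloxy)cyclohexyl]but-3-en-2-ol | C=C1CC[C@H](Br)C(C)(C)[C@@H]1/C([Si](C)(C)Cc1ccccc1)=C/[C@@](C)(O)[C@H]1CC[C@@](C)(O[Si](C)(C)C)[C@@H](Br)C1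
F3 | step 2 | (1R,2R,5S)-2-hydroxy-2-methyl-5-(prop-1-en-2-yl)cyclohexyl acetate | C=C(C)[C@H]1CC[C@@](C)(O)[C@H](OC(C)=O)C1
F4 | step 2 | (1R,2R,5S)-2-methyl-5-(prop-1-en-2-yl)-2-(trimethylsilyloxy)cyclohexyl acetate | C=C(C)[C@H]1CC[C@@](C)(O[Si](C)(C)C)[C@H](OC(C)=O)C1
F5 | step 2 | (1R,2R,5S)-2-methyl-5-(prop-1-en-2-yl)-2-(trimethylsilyloxy)cyclohexan-1-ol | C=C(C)[C@H]1CC[C@@](C)(O[Si](C)(C)C)[C@H](O)C1
F6 | step 9 | (1R,3R)-3-[(E)-2-iodoethenyl]-2,2-dimethyl-4-methylidenecyclohexan-1-ol | C=C1CC[C@@H](O)C(C)(C)[C@@H]1/C=C/I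
F7 | step 9 | (1S,3R)-1-bromo-3-[(E)-2-iodoethenyl]-2,2-dimethyl-4-methylidenecyclohexane | C=C1CC[C@H](Br)C(C)(C)[C@@H]1/C=C/I
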